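**Retrosynthetic overview**

1. Target 15 ⇒ triol 13 by selective isovalerylation of the benzylic O1' ⇒ acetonide 12 by ketal hydrolysis.
2. Feature used: the bond from C6 of the coumarin benzo ring to the benzylic, acyloxy-bearing C1' leads into the threo C1'(O)–C2'(O) diol and the C3' dimethyl carbinol. This array is tartaric acid with one carboxyl turned into C3'(CH3)2OH and the other exchanged for the arene.
3. Key disconnection C6–C1': 12 ⇒ redox-active ester 6 + 6-iodo-7-methoxycoumarin 11, by nickel-catalysed reductive decarboxylative arylation; C1' is set trans to the C2' substituent on the dioxolane.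
4. 6 ⇒ D-tartrate acetonide diester 1 (half-saponification, MeMgBr, N-hydroxyphthalimide 5); 11 ⇒ 2-hydroxy-4-methoxybenzaldehyde 7 (iodination, Wittig lactonisation).
5. Ring order: the dioxolane ring comes with 1 and serves only as a temporary stereocontrol ring; the pyran-2-one ring is closed in step 5, before the coupling; no ring is formed in or after the key step.

Key step: step 6

Remark: the side chain is numbered C1' (benzylic), C2', C3'. The target SMILES reads as (1'R,2'S), the threo diol, which corresponds to the (4S,5S) acetonide of dimethyl D-tartrate.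

**Route**

Step 1
Reactants: 1 dimethyl (4S,5S)-2,2-dimethyl-1,3-dioxolane-4,5-dicarboxylate
Product: 2 (4S,5S)-5-(methoxycarbonyl)-2,2-dimethyl-1,3-dioxolane-4-carboxylic acid
Conditions: KOH (1.0 equiv), MeOH, 0 °C to rt; then 1 M HCl to pH 3, 0 °C
Reagents that add atoms: potassium hydroxide, [K+].[OH-]
Why: Mono-saponification of a C2-symmetric diester: the two esters are homotopic, so one equivalent of hydroxide should give a single half-ester whose carboxylate charge slows the second hydrolysis, and the stereocentres are not touched.

Step 2
Reactants: 2 (4S,5S)-5-(methoxycarbonyl)-2,2-dimethyl-1,3-dioxolane-4-carboxylic acid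
Product: 4 (4S,5S)-5-(2-hydroxypropan-2-yl)-2,2-dimethyl-1,3-dioxolane-4-carboxylic acid, via acetyl dioxolane acid 3 (not isolated)
Conditions: MeMgBr (4 equiv), THF, −20 °C to rt; then 1 M HCl to pH 3, 0 °C
Reagents that add atoms: methylmagnesium bromide, C[Mg]Br
Why: Grignard addition to an ester: the first equivalent only deprotonates the acid to a bromomagnesium carboxylate that resists attack, two further equivalents take the methyl ester through ketone 3 to the tertiary carbinol, and the trans hydroxy acid cannot lactonise because that would need a trans-fused bicyclo[3.3.0] lactone.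

Step 3
Reactants: 4 (4S,5S)-5-(2-hydroxypropan-2-yl)-2,2-dimethyl-1,3-dioxolane-4-carboxylic acid; 5 N-hydroxyphthalimide
Product: 6 1,3-dioxoisoindolin-2-yl (4S,5S)-5-(2-hydroxypropan-2-yl)-2,2-dimethyl-1,3-dioxolane-4-carboxylate
Conditions: N,N'-diisopropylcarbodiimide (1.1 equiv), DMAP (5 mol%), CH2Cl2, 0 °C to rt
Reagents that add atoms: none
Why: Carbodiimide (Steglich-type) esterification gives the redox-active ester; the tertiary alcohol is too hindered to compete, and the ester is used without long storage.

Step 4
Reactants: 7 2-hydroxy-4-methoxybenzaldehyde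
Product: 8 2-hydroxy-5-iodo-4-methoxybenzaldehyde
Conditions: ICl (1.05 equiv), AcOH, rt
Reagents that add atoms: iodine monochloride, ClI
Why: Electrophilic aromatic iodination: C5 is para to the phenol, ortho to the methoxy group and meta to the formyl group, and is less hindered than C3, which lies between the two oxygen substituents.

Step 5
Reactants: 8 2-hydroxy-5-iodo-4-methoxybenzaldehyde; 9 ethyl (triphenylphosphoranylidene)acetate
Product: 11 6-iodo-7-methoxy-2H-chromen-2-one, via E-cinnamate ester 10 (not isolated)
Conditions: PhNEt2, reflux (about 215 °C), N2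
Reagents that add atoms: none
Why: Wittig olefination with a stabilised ylide, then thermal E/Z equilibration of cinnamate 10 and lactonisation of the Z isomer onto the ortho phenol, the established one-pot route from salicylaldehydes to coumarins, closes the pyran-2-one ring.

Step 6
Reactants: 6 1,3-dioxoisoindolin-2-yl (4S,5S)-5-(2-hydroxypropan-2-yl)-2,2-dimethyl-1,3-dioxolane-4-carboxylate; 11 6-iodo-7-methoxy-2H-chromen-2-one
Product: 12 6-[(4R,5S)-5-(2-hydroxypropan-2-yl)-2,2-dimethyl-1,3-dioxolan-4-yl]-7-methoxy-2H-chromen-2-one
Conditions: 6 (1.5 equiv), NiBr2·glyme (10 mol%), 4,4'-di-tert-butyl-2,2'-bipyridine (12 mol%), Zn powder (2 equiv), DMA, 25 °C, Ar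
Reagents that add atoms: none
Why: Zinc reduces the NiBr2/bipyridine precatalyst to zerovalent nickel, which inserts into the C6–I bond of 11, while single-electron reduction of ester 6 expels phthalimide anion and CO2 to leave the oxygen-stabilised 1,3-dioxolan-4-yl radical; the arylnickel species traps this radical, the resulting trivalent aryl(alkyl)nickel complex reductively eliminates the C6–C1' bond, and zinc returns monovalent nickel to the cycle. The closest known reaction type is the nickel-catalysed reductive (cross-electrophile) decarboxylative arylation of N-hydroxyphthalimide esters with aryl iodides, which is established for alpha-oxy acids. No ring is closed. The carboxyl-bearing stereocentre of 6 is erased in the planar radical, and the new C1' centre is set by the surviving C5 centre: the bulky 2-hydroxypropan-2-yl group shields its own face of the five-membered ring, so nickel and then the aryl group should be delivered anti to it, giving the trans-(4R,5S)-dioxolane, that is the threo diol. The step needs cross-coupling over homo-coupling and tolerance of the coumarin Michael acceptor; the first is secured because the two electrophiles are activated by different mechanisms (two-electron oxidative addition for the aryl iodide, one-electron reduction for the ester, used in excess), the second by fast capture of the radical at nickel under neutral conditions at room temperature, which also leave the lactone, the acetonide and the free tertiary alcohol untouched.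

Step 7
Reactants: 12 6-[(4R,5S)-5-(2-hydroxypropan-2-yl)-2,2-dimethyl-1,3-dioxolan-4-yl]-7-methoxy-2H-chromen-2-one
Product: 13 7-methoxy-6-[(1R,2S)-1,2,3-trihydroxy-3-methylbutyl]-2H-chromen-2-one
Conditions: AcOH/H2O 4:1, 45 °C
Reagents that add atoms: none
Why: Acid-catalysed acetal hydrolysis through the oxocarbenium ion at the ketal carbon breaks no bond to C1' or C2', so both stereocentres are retained, and the weak acid should avoid ionisation of the benzylic C1'–O bond and dehydration of the tertiary alcohol.

Step 8
Reactants: 13 7-methoxy-6-[(1R,2S)-1,2,3-trihydroxy-3-methylbutyl]-2H-chromen-2-one; 14 3-methylbutanoic anhydride (isovaleric anhydride)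
Product: 15 (1R,2S)-2,3-dihydroxy-1-(7-methoxy-2-oxo-2H-chromen-6-yl)-3-methylbutyl 3-methylbutanoate
Conditions: 14 (1.05 equiv), Et3N (1.5 equiv), DMAP (5 mol%), CH2Cl2, −40 to −20 °C; pH 7 buffer work-up
Reagents that add atoms: none
Why: DMAP-catalysed acylation under kinetic control: the tertiary C3' hydroxyl is inert, the C2' hydroxyl is neopentyl-like (flanked by the fully substituted C3') and should react much more slowly than the benzylic C1' hydroxyl, and low temperature, near-stoichiometric anhydride and a neutral work-up limit bis-acylation and 1'→2' acyl migration; no stereocentre is touched.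

**Compound list**

1 | dimethyl (4S,5S)-2,2-dimethyl-1,3-dioxolane-4,5-dicarboxylate (acetonide of dimethyl D-tartrate) | COC(=O)[C@H]1OC(C)(C)O[C@@H]1C(=O)OC | starting material
2 | (4S,5S)-5-(methoxycarbonyl)-2,2-dimethyl-1,3-dioxolane-4-carboxylic acid | OC(=O)[C@H]1OC(C)(C)O[C@@H]1C(=O)OC | intermediate
3 | (4S,5S)-5-acetyl-2,2-dimethyl-1,3-dioxolane-4-carboxylic acid (present as its bromomagnesium carboxylate) | OC(=O)[C@H]1OC(C)(C)O[C@@H]1C(C)=O | intermediate
4 | (4S,5S)-5-(2-hydroxypropan-2-yl)-2,2-dimethyl-1,3-dioxolane-4-carboxylic acid | OC(=O)[C@H]1OC(C)(C)O[C@@H]1C(C)(C)O | intermediate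
5 | N-hydroxyphthalimide | ON1C(=O)c2ccccc2C1=O | starting material
6 | 1,3-dioxoisoindolin-2-yl (4S,5S)-5-(2-hydroxypropan-2-yl)-2,2-dimethyl-1,3-dioxolane-4-carboxylate | O=C(ON1C(=O)c2ccccc2C1=O)[C@H]1OC(C)(C)O[C@@H]1C(C)(C)O | intermediate
7 | 2-hydroxy-4-methoxybenzaldehyde | COc1ccc(C=O)c(O)c1 | starting material
8 | 2-hydroxy-5-iodo-4-methoxybenzaldehyde | COc1cc(O)c(C=O)cc1I | intermediate
9 | ethyl (triphenylphosphoranylidene)acetate | CCOC(=O)C=P(c1ccccc1)(c1ccccc1)c1ccccc1 | starting material
10 | ethyl (E)-3-(2-hydroxy-5-iodo-4-methoxyphenyl)prop-2-enoate | CCOC(=O)/C=C/c1cc(I)c(OC)cc1O | intermediate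
11 | 6-iodo-7-methoxy-2H-chromen-2-one | COc1cc2oc(=O)ccc2cc1I | intermediate
12 | 6-[(4R,5S)-5-(2-hydroxypropan-2-yl)-2,2-dimethyl-1,3-dioxolan-4-yl]-7-methoxy-2H-chromen-2-one | COc1cc2oc(=O)ccc2cc1[C@H]1OC(C)(C)O[C@@H]1C(C)(C)O | intermediate
13 | 7-methoxy-6-[(1R,2S)-1,2,3-trihydroxy-3-methylbutyl]-2H-chromen-2-one | COc1cc2oc(=O)ccc2cc1[C@@H](O)[C@H](O)C(C)(C)O | intermediate
14 | 3-methylbutanoic anhydride (isovaleric anhydride) | CC(C)CC(=O)OC(=O)CC(C)C | starting material
15 | (1R,2S)-2,3-dihydroxy-1-(7-methoxy-2-oxo-2H-chromen-6-yl)-3-methylbutyl 3-methylbutanoate | COc1cc2oc(=O)ccc2cc1[C@@H](OC(=O)CC(C)C)[C@H](O)C(C)(C)O | target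

**Step count**

Total steps: 8. Longest linear sequence: 6 steps (steps 1, 2, 3, 6, 7, 8 from 1); the coumarin branch is steps 4 and 5.

**Steps most likely to fail**

Step 6. The dioxolanyl radical may be lost to hydrogen abstraction, dimerisation or addition to the C3–C4 double bond of the coumarin, while 11 is consumed by hydrodeiodination or biaryl formation, so that cross-coupling stalls. Fallback, from 11 and 6 back to 12: switch from the cross-electrophile manifold to a decarboxylative Negishi arylation. Zinc insertion into 11 (Zn powder, LiCl, THF, 25–40 °C) should give (7-methoxy-2-oxo-2H-chromen-6-yl)zinc iodide F1. F1 is then coupled with ester 6 under NiCl2·glyme and 4,4'-di-tert-butyl-2,2'-bipyridine in THF/DMF at rt. The aryl group then reaches nickel by transmetalation and no longer depends on reductive turnover in the presence of the aryl iodide. The same trans delivery to the dioxolanyl radical is expected, giving 12.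

Step 8. Acylation may occur at O2' or at both secondary hydroxyls, and the ester may migrate from O1' to O2' during reaction or work-up. Fallback, from 13 back to 15: mask the C2'/C3' diol temporarily as a boronate. Condensation of 13 with PhB(OH)2 (toluene, azeotropic removal of water) should give 6-[(R)-[(4S)-5,5-dimethyl-2-phenyl-1,3,2-dioxaborolan-4-yl](hydroxy)methyl]-7-methoxy-2H-chromen-2-one F2. The boronate isomers interconvert: the O1'/O2' isomer exposes only the unreactive tertiary hydroxyl, the six-membered O1'/O3' isomer only the most hindered one, so acylation should drain the mixture through F2. Acylation with 14 (pyridine, DMAP, CH2Cl2, 0 °C) should give (R)-[(4S)-5,5-dimethyl-2-phenyl-1,3,2-dioxaborolan-4-yl](7-methoxy-2-oxo-2H-chromen-6-yl)methyl 3-methylbutanoate F3. Neutral transesterification with excess pinacol (CH2Cl2, rt) then releases 15. Bis-acylation is excluded because O2' stays bound to boron throughout.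

Step 2. The bromomagnesium carboxylate may precipitate and leave the ester partly unreacted, the carboxylate may be attacked, or ketone 3 may enolise with epimerisation at C5. Fallback, from 1 back to 4: invert the order so that no carboxylate is present during the Grignard step. Diester 1 with MeMgBr (2.1 equiv, THF, −78 °C, slow addition) should give methyl (4S,5S)-5-(2-hydroxypropan-2-yl)-2,2-dimethyl-1,3-dioxolane-4-carboxylate F4. The second methyl adds to the more reactive ketone at the same carbon, and F4 is separated from recovered 1 and the bis-carbinol. Saponification of F4 (LiOH, THF/H2O, 0 °C, then acidification to pH 3) gives 4.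

**Further compounds**

F1 | step 6 | (7-methoxy-2-oxo-2H-chromen-6-yl)zinc iodide | COc1cc2oc(=O)ccc2cc1[Zn]I
F2 | step 8 | 6-[(R)-[(4S)-5,5-dimethyl-2-phenyl-1,3,2-dioxaborolan-4-yl](hydroxy)methyl]-7-methoxy-2H-chromen-2-one | COc1cc2oc(=O)ccc2cc1[C@@H](O)[C@@H]1OB(c2ccccc2)OC1(C)C
F3 | step 8 | (R)-[(4S)-5,5-dimethyl-2-phenyl-1,3,2-dioxaborolan-4-yl](7-methoxy-2-oxo-2H-chromen-6-yl)methyl 3-methylbutanoate | COc1cc2oc(=O)ccc2cc1[C@@H](OC(=O)CC(C)C)[C@@H]1OB(c2ccccc2)OC1(C)C
F4 | step 2 | methyl (4S,5S)-5-(2-hydroxypropan-2-yl)-2,2-dimethyl-1,3-dioxolane-4-carboxylate | COC(=O)[C@H]1OC(C)(C)O[C@@H]1C(C)(C)O
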